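**Plan** (pyrrole numbered N1, C2 = aryl-bearing carbon, C3, C4, C5)
- Retrosynthesis: C3–Br and C5–Br are cut first (late electrophilic bromination), then the N-Boc and O-methyl groups. N1–C2 and C4–Br are cut together, which opens the pyrrole to an amino-ynone, and the carbonyl–alkyne bond C2–C3 is cut last.
- Enabling feature: in the pyrrole ring C4 carries Br and lies β to C2, the carbon bonded to the dibromophenol ring, while C5 links C4 to N1. The array C2–C3–C4(Br)–C5–N1 is an aryl ynone ArC(=O)–C≡C–CH2–N that has taken up HBr at its β-carbon and lost water.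
- Forward: the benzene ring is bought with both bromines in 3,5-dibromosalicylic acid (1). O-methylation, activation as the acid chloride and acyl Sonogashira coupling with N-Boc-propargylamine (2) join the chain.
- The pyrrole is the only ring built. It closes in step 5 with C4–Br already in place, and deprotection plus two NBS brominations complete the target.
- Stereochemistry: the target has no stereocentre. Only the geometry of a transient bromoenone matters, and equilibration supplies it.

Key step: step 5

Remark: the target is achiral (no stereocentre, and the aryl–pyrrole axis flanked only by OH, Br and NH is assumed to rotate freely at room temperature), so no enantiomer has to be selected.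

**Step 1**
Reactants: 1 3,5-dibromosalicylic acid
Product: 4 methyl 3,5-dibromo-2-methoxybenzoate, via methyl 3,5-dibromo-2-hydroxybenzoate 3 (not isolated)
Conditions: MeI (3 equiv), K2CO3 (3 equiv), DMF, rt → 50 °C
Reagents that add atoms: iodomethane, CI
Why: Exhaustive SN2 O-alkylation (Williamson type), first of the carboxylate and then of the hindered, hydrogen-bonded phenoxide, should mask both acidic sites in one operation while the aryl bromides stay inert.

**Step 2**
Reactants: 4 methyl 3,5-dibromo-2-methoxybenzoate
Product: 5 3,5-dibromo-2-methoxybenzoic acid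
Conditions: LiOH·H2O, THF/MeOH/H2O, 40 °C; then 1 M HCl
Reagents that add atoms: lithium hydroxide, [Li+].[OH-]
Why: Ester saponification (BAc2) frees the carboxylic acid, and neither the aryl methyl ether nor the aryl bromides react with aqueous hydroxide at this temperature.

**Step 3**
Reactants: 5 3,5-dibromo-2-methoxybenzoic acid
Product: 6 3,5-dibromo-2-methoxybenzoyl chloride
Conditions: (COCl)2, DMF (cat.), CH2Cl2, 0 °C → rt; concentrated and used crude
Reagents that add atoms: oxalyl chloride, ClC(=O)C(Cl)=O
Why: Acid chloride formation through the Vilsmeier-type chloroiminium species from oxalyl chloride and catalytic DMF is mild, gives only volatile by-products and leaves the ether and the bromides untouched.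

**Step 4**
Reactants: 6 3,5-dibromo-2-methoxybenzoyl chloride; 2 N-Boc-propargylamine
Product: 7 tert-butyl N-[4-(3,5-dibromo-2-methoxyphenyl)-4-oxobut-2-yn-1-yl]carbamate
Conditions: PdCl2(PPh3)2 (2 mol %), CuI (4 mol %), Et3N (1.05 equiv), THF, rt
Reagents that add atoms: none
Why: In this acyl Sonogashira coupling Pd(0) inserts into the C(O)–Cl bond at room temperature far faster than into the two aryl C–Br bonds, which are meta to the carbonyl and ortho/para to the donating methoxy group, and a single equivalent of amine keeps the base-sensitive amino-ynone from isomerising.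

**Step 5**
Reactants: 7 tert-butyl N-[4-(3,5-dibromo-2-methoxyphenyl)-4-oxobut-2-yn-1-yl]carbamate
Product: 11 tert-butyl 4-bromo-2-(3,5-dibromo-2-methoxyphenyl)pyrrole-1-carboxylate, via Z-bromoenone 8 (not isolated), via E-bromoenone 9 (not isolated), via cyclic hemiaminal 10 (not isolated)
Conditions: LiBr (5 equiv), p-TsOH·H2O (2 equiv), THF/t-BuOH, rt → 40 °C
Reagents that add atoms: lithium bromide, [Li+].[Br-]
Why: LiBr and TsOH generate HBr in situ; the protonated ynone 7 accepts bromide at the alkyne carbon β to the carbonyl (future C4), and protonation of the resulting allenol should give first the anti-adduct 8 (Z, Br cis to the aroyl group), which equilibrates with 9 (E, CH2NHBoc cis to the aroyl group) by reversible bromide addition–elimination. Only 9 can close: its carbamate nitrogen attacks the activated ketone carbon in a 5-exo-trig mode (N1–C2) to give hemiaminal 10, which ionises to an N-acyliminium ion and loses a C5 proton, so that water leaves and the aromatic pyrrole 11 forms irreversibly and drains the Z/E equilibrium. The closest known reaction type is the conjugate hydroiodination–cyclocondensation of N-Boc-4-aminobut-2-yn-1-ones with NaI/TsOH to N-Boc-4-iodopyrroles (and the related halide/acid route from 4-oxy-ynones to 3-halofurans), while conjugate hydrobromination of ynones with LiBr and a Brønsted acid is standard on its own. No lasting stereocentre is made, since the carbinol carbon of 10 is racemic and becomes sp2 on dehydration. The step needs β-regioselectivity, secured by the polarisation of the alkyne by the aroyl group, and access to the E geometry, secured by equilibration under the thermodynamic drain of aromatisation. It also needs chemoselectivity: t-BuOH as co-solvent and a sulfonic acid near room temperature should spare the Boc group, the methyl ether keeps the phenol oxygen from adding to the enone, and the aryl bromides are spectators.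

**Step 6**
Reactants: 11 tert-butyl 4-bromo-2-(3,5-dibromo-2-methoxyphenyl)pyrrole-1-carboxylate
Product: 12 2,4-dibromo-6-(4-bromo-1H-pyrrol-2-yl)phenol
Conditions: BBr3 (4 equiv), CH2Cl2, −78 → 0 °C; then H2O
Reagents that add atoms: none
Why: Lewis-acid ether cleavage with boron tribromide demethylates the hindered anisole and the same reagent fragments the tert-butyl carbamate (loss of the tert-butyl group, then of CO2), while a β-bromine on a pyrrole is the acid-stable regioisomer and should stay at C4.

**Step 7**
Reactants: 12 2,4-dibromo-6-(4-bromo-1H-pyrrol-2-yl)phenol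
Product: 14 pentabromopseudilin [2,4-dibromo-6-(3,4,5-tribromo-1H-pyrrol-2-yl)phenol], via 4,5-dibromopyrrole phenol 13 (not isolated)
Conditions: NBS (2.05 equiv), THF, −78 °C → rt, dark
Reagents that add atoms: N-bromosuccinimide, O=C1CCC(=O)N1Br
Why: In this electrophilic aromatic bromination the NH-pyrrole is by far the most nucleophilic ring, its only open positions are C5 (α, attacked first) and C3, and both ortho positions and the para position of the phenol are already occupied, so two equivalents of NBS should stop at the pentabromide.

**Compound list**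
1 | 3,5-dibromosalicylic acid | OC(=O)c1cc(Br)cc(Br)c1O | starting material
2 | N-Boc-propargylamine (tert-butyl N-prop-2-ynylcarbamate) | CC(C)(C)OC(=O)NCC#C | starting material
3 | methyl 3,5-dibromo-2-hydroxybenzoate (not isolated) | COC(=O)c1cc(Br)cc(Br)c1O | intermediate
4 | methyl 3,5-dibromo-2-methoxybenzoate | COC(=O)c1cc(Br)cc(Br)c1OC | intermediate
5 | 3,5-dibromo-2-methoxybenzoic acid | COc1c(Br)cc(Br)cc1C(O)=O | intermediate
6 | 3,5-dibromo-2-methoxybenzoyl chloride | COc1c(Br)cc(Br)cc1C(Cl)=O | intermediate
7 | tert-butyl N-[4-(3,5-dibromo-2-methoxyphenyl)-4-oxobut-2-yn-1-yl]carbamate | CC(C)(C)OC(=O)NCC#CC(=O)c1cc(Br)cc(Br)c1OC | intermediate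
8 | tert-butyl N-[(2Z)-2-bromo-4-(3,5-dibromo-2-methoxyphenyl)-4-oxobut-2-en-1-yl]carbamate, Br cis to aroyl (not isolated) | CC(C)(C)OC(=O)NC/C(Br)=C/C(=O)c1cc(Br)cc(Br)c1OC | intermediate
9 | tert-butyl N-[(2E)-2-bromo-4-(3,5-dibromo-2-methoxyphenyl)-4-oxobut-2-en-1-yl]carbamate, CH2NHBoc cis to aroyl (not isolated) | CC(C)(C)OC(=O)NC/C(Br)=C\C(=O)c1cc(Br)cc(Br)c1OC | intermediate
10 | tert-butyl 4-bromo-2-(3,5-dibromo-2-methoxyphenyl)-2-hydroxy-2,5-dihydropyrrole-1-carboxylate, racemic (not isolated) | CC(C)(C)OC(=O)N1CC(Br)=CC1(O)c1cc(Br)cc(Br)c1OC | intermediate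
11 | tert-butyl 4-bromo-2-(3,5-dibromo-2-methoxyphenyl)pyrrole-1-carboxylate | CC(C)(C)OC(=O)n1cc(Br)cc1-c1cc(Br)cc(Br)c1OC | intermediate
12 | 2,4-dibromo-6-(4-bromo-1H-pyrrol-2-yl)phenol | Oc1c(Br)cc(Br)cc1-c1cc(Br)c[nH]1 | intermediate
13 | 2,4-dibromo-6-(4,5-dibromo-1H-pyrrol-2-yl)phenol (not isolated) | Oc1c(Br)cc(Br)cc1-c1cc(Br)c(Br)[nH]1 | intermediate
14 | pentabromopseudilin, 2,4-dibromo-6-(3,4,5-tribromo-1H-pyrrol-2-yl)phenol (achiral) | Oc1c(Br)cc(Br)cc1-c1[nH]c(Br)c(Br)c1Br | target

**Total step count:** 7. **Longest linear sequence:** 7 steps (1 → 14); 2 enters as purchased in step 4.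

**Steps most likely to fail**

Step 5.
- Risk: bromide is a weaker nucleophile and a poorer leaving group than iodide. Conjugate addition may therefore be slow, and Z-to-E equilibration may lag so far that the sequence stalls before ring closure. Prolonged acid exposure could then bring loss of the carbamate or attack of the methoxy oxygen on the β-carbon.
- Fallback: setting out from 7, the established iodide variant (NaI, p-TsOH·H2O, THF/t-BuOH, rt) should give tert-butyl 2-(3,5-dibromo-2-methoxyphenyl)-4-iodopyrrole-1-carboxylate F1. Iodine–magnesium exchange (i-PrMgCl·LiCl, THF, −40 °C) is much faster at C–I than at the aryl C–Br bonds and should give [1-(tert-butoxycarbonyl)-5-(3,5-dibromo-2-methoxyphenyl)pyrrol-3-yl]magnesium chloride F2. Quenching with 1,2-dibromotetrachloroethane comes back to the route at 11.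

Step 6.
- Risk: the tert-butyl cation is released next to a pyrrole whose C3 and C5 are still open, so Friedel–Crafts tert-butylation may compete with clean deprotection. Acid-induced oligomerisation of the NH-pyrrole is a second possible loss.
- Fallback: the order of events is changed. Setting out from 11, nucleophilic carbamate cleavage (NaOMe, MeOH/THF, rt) should give 4-bromo-2-(3,5-dibromo-2-methoxyphenyl)-1H-pyrrole F3. NBS (2 equiv, THF, −78 °C → rt) should give 2,3,4-tribromo-5-(3,5-dibromo-2-methoxyphenyl)-1H-pyrrole F4. BBr3 (CH2Cl2, −78 → 0 °C) then meets a fully substituted, deactivated pyrrole with no cation source present, and the sequence comes back to the route at 14, bypassing 12.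

Step 4.
- Risk: palladium may insert competitively into an aryl C–Br bond, the alkyne may undergo copper-mediated oxidative homocoupling, or the amino-ynone may degrade under the base.
- Fallback: the C–C bond is made without a transition metal. Setting out from 6, MeNH(OMe)·HCl and Et3N in CH2Cl2 should give 3,5-dibromo-N,2-dimethoxy-N-methylbenzamide F5. Compound 2 is deprotonated twice (n-BuLi, 2 equiv, THF, −78 °C, 2 in slight excess so that no butyllithium remains) to tert-butyl N-lithio-N-(3-lithioprop-2-ynyl)carbamate F6. Addition of F6 to F5 and an NH4Cl quench come back to the route at 7.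

**Further compounds**
F1 | step 5 | tert-butyl 2-(3,5-dibromo-2-methoxyphenyl)-4-iodopyrrole-1-carboxylate | CC(C)(C)OC(=O)n1cc(I)cc1-c1cc(Br)cc(Br)c1OC
F2 | step 5 | [1-(tert-butoxycarbonyl)-5-(3,5-dibromo-2-methoxyphenyl)pyrrol-3-yl]magnesium chloride | CC(C)(C)OC(=O)n1cc([Mg]Cl)cc1-c1cc(Br)cc(Br)c1OC
F3 | step 6 | 4-bromo-2-(3,5-dibromo-2-methoxyphenyl)-1H-pyrrole | COc1c(Br)cc(Br)cc1-c1cc(Br)c[nH]1
F4 | step 6 | 2,3,4-tribromo-5-(3,5-dibromo-2-methoxyphenyl)-1H-pyrrole | COc1c(Br)cc(Br)cc1-c1[nH]c(Br)c(Br)c1Br
F5 | step 4 | 3,5-dibromo-N,2-dimethoxy-N-methylbenzamide | CON(C)C(=O)c1cc(Br)cc(Br)c1OC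
F6 | step 4 | tert-butyl N-lithio-N-(3-lithioprop-2-ynyl)carbamate | [Li]C#CCN([Li])C(=O)OC(C)(C)C
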